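The constants used here are made up.

You are putting 0.010 M of starting material and 5.00 mM of other conformer, with 2.00 mM of protic impurity beside them, through each set-up below, and you want target out.

    starting material → decomposition product (k1 = 2.5 × 10⁻⁵ /s)
    starting material → target (k2 = 0.0038 /s)
    target ⇌ isomer of the product (K3 = 11, k3 = 0.0039 /s)
    other conformer → isomer of the product (k4 = 0.49 /s)
    other conformer + protic impurity → quenched substrate (k5 = 82 /M/s)
    starting material ⇌ other conformer (K6 = 0.0059, k6 = 2.7 × 10⁻⁴ /s)

common to all: protic impurity 2.00 mM

| charge | starting material | other conformer | remark | time |
|---|---|---|---|---|
| Friday's | 0.010 M | 5.00 mM | a single well-mixed tank run continuously and read at steady state, 12 min in it on average |  |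
| Tuesday's | 0.010 M | 5.00 mM (fed, over 9.60 min) | a stirred flask in which other conformer is dosed at a steady rate over 9.60 min without added volume, worked up at 12 min | 12 min |
| Sunday's | 0.010 M (fed, over 9.60 min) | 5.00 mM | a stirred flask in which starting material is dosed at a steady rate over 9.60 min without added volume, worked up at 12 min | 12 min |
| Wednesday's | 0.010 M | 5.00 mM | a closed flask charged with all of it at once and left for 12 min | 12 min |

- the set-up with the highest amount of target at the outlet or at the end, in percent of the starting material and other conformer together put in ("none" if the first two lie within 2 percentage points) (Friday's / Tuesday's / Sunday's / Wednesday's / none)
- amount of target at the outlet or at the end, in percent of the starting material and other conformer together put in, Friday's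
- amount of target at the outlet or at the end, in percent of the starting material and other conformer together put in, Tuesday's
- amount of target at the outlet or at the end, in percent of the starting material and other conformer together put in, Sunday's
- amount of target at the outlet or at the end, in percent of the starting material and other conformer together put in, Wednesday's

- the stated concentrations are those of everything mixed, before any reaction; amounts are the same in each set-up
- the feed brings no volume worth counting
- run time (Tuesday's): 12 min

Where does the other conformer go? It disappears at 0.700 /s at the start, far faster than starting material makes target at 0.0038 /s. At that moment 70.0% of its loss goes to isomer of the product; I carry that share over the whole charge and reckon 3.50 mM, so I look to starting material for target and reckon Tuesday's dosing of the other conformer as Wednesday's single charge.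

Does target last? It relaxes towards 8.33% of the target-plus-isomer pool at 0.00425 /s, about the rate at which starting material goes, 0.00409 /s. The excess over that share therefore follows the curve for consecutive steps with equal constants: 91.7% of the charge, times the constant of the step to target, times the age, times the relaxation's decay at that age. That excess peaks at 3.92 min, earlier than 12 min, so past the peak a younger charge of starting material holds more target.

How old is the starting material? In Sunday's flask it is 7.20 min: the run time less half the dosing time, its mean age at work-up. That gives an excess of 2.39 mM, and with the pool's share, 3.39 mM of target, or 22.6%. Averaging the curve over the real ages, from 2.40 min up, gives 0.954 of that excess.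

At age 12 min, I reckon Wednesday's flask at 2.26 mM, which is 15.1%, and Tuesday's at 15.1%. The averaging error of 0.110 mM is smaller than Sunday's reckoned lead of 1.13 mM. Friday's tank spreads its ages widely, so I use steady balances there: 2.44 mM, or 16.3%. My pick is Sunday's.

The forecast, choosing to “treat it as quasi-steady” for the other conformer, gives Friday's 16.6%, Tuesday's 15.8%, Sunday's 22.4% and Wednesday's 15.9%, and names Sunday's.

The simulation gives Friday's 16.6%, Tuesday's 15.8%, Sunday's 22.4% and Wednesday's 15.9%, with Sunday's ahead. The largest single effect holding Sunday's down is the loss of target to isomer of the product, both ways: without that step the flask gives 50.9%, which accounts for 37% of what is missing. Part of Sunday's lead is the slow dosing: charged in one go, that flask gives 15.9% against 22.4%, as its mean age goes from 7.20 min to 12 min. Sunday's with 0.013 M of other conformer keeps that age, so my excess stays 2.39 mM while the amount put in grows, and I reckon 16.8%; that flask gave 17.5%.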